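The target is read as a formaldehyde aldol adduct: the exocyclic C7–O lies β to the ring ketone C2 (ring: C1 carbinol, C2=O, C3=C4, C5–OH, C6–OBz), so the C7–C1 bond is cut to an enolate across C1=C2 of a cyclohexenone carrying a silyloxy group on C1. One operation joins that enolate, monomeric formaldehyde and benzoyl chloride: it creates the quaternary C1 with C7 axial, cis to O6, and delivers the primary benzoate. The enolate precursor is (−)-quinic acid in a rotated mapping: its carboxyl carbon is excised to leave the ketone C2, its trans-4,5-diol, locked as a butane-2,3-diacetal, becomes C5/C6, and its C6 methylene becomes C1.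

Key step: step 6

Remark on numbering: quinic acid numbering is used for 1–6 (cis-3,4-diol, trans-4,5-diol), cyclohex-2-enone numbering for 7–10, and target numbering (C1 carbinol, C2 ketone, C3=C4, C5 CHOH, C6 CHOBz, C7 exocyclic CH2) for 13–20; BDA = butane-2,3-diacetal, a trans-fused 2,3-dimethoxy-2,3-dimethyl-1,4-dioxane with both acetal carbons S and both OMe groups axial.

Step 1
Reactants: 1 (−)-quinic acid; 2 butane-2,3-dione
Product: 3 methyl quinate 4,5-O-butane-2,3-diacetal (1-OH and 3-OH free)
Conditions: butane-2,3-dione, HC(OMe)3, MeOH, CSA (cat.), reflux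
Reagents that add atoms: butane-2,3-dione 2 (CC(=O)C(C)=O); methanol (CO); trimethyl orthoformate (COC(OC)OC)
Why: Ley diacetal formation with concurrent Fischer esterification; only the trans-diequatorial 4,5-diol can give the doubly anomerically stabilised trans-fused dioxane, so the axial 3-OH stays free.

Step 2
Reactants: 3 methyl quinate 4,5-O-butane-2,3-diacetal
Product: 4 BDA-protected 1-(hydroxymethyl)cyclohexane-1,3,4,5-tetrol (triol: 1-OH, 3-OH and CH2OH free)
Conditions: NaBH4, EtOH, 0 °C → rt
Reagents that add atoms: none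
Why: Borohydride reduction of an α-hydroxy ester, which is activated by the neighbouring hydroxyl, gives the primary alcohol while the acetals are inert.

Step 3
Reactants: 4 BDA-protected triol
Product: 5 (3R,4R,5R)-3,4,5-trihydroxycyclohexan-1-one 4,5-O-butane-2,3-diacetal
Conditions: NaIO4, THF/H2O (pH 7 buffer), 0 °C → rt
Reagents that add atoms: none
Why: Malaprade periodate cleavage of the only free vicinal diol (tertiary C1–OH/CH2OH) removes the former carboxyl carbon as formaldehyde and leaves the ring ketone.

Step 4
Reactants: 5 β-hydroxy ketone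
Product: 7 (4R,5R)-4,5-dihydroxycyclohex-2-en-1-one 4,5-O-butane-2,3-diacetal, via 3-O-mesylate 6 (not isolated)
Conditions: MsCl, Et3N, CH2Cl2, 0 °C → rt
Reagents that add atoms: none
Why: Mesylation of the axial β-hydroxyl and E1cB elimination give the conjugated enone, whereas the equatorial acetal oxygen on the other β-carbon is a poor, misaligned leaving group and the diacetal survives.

Step 5
Reactants: 7 BDA-protected (4R,5R)-enone
Product: 10 (4R,5S,6S)-6-(triethylsilyloxy) derivative of enone 7 (silyloxy group axial; cis to O5), via sodium dienolate 8 (not isolated), via sodium 6-alkoxide 9 (not isolated)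
Conditions: NaHMDS, THF, −78 °C; 2-(phenylsulfonyl)-3-phenyloxaziridine; then Et3SiCl, −78 → 0 °C
Reagents that add atoms: 2-(phenylsulfonyl)-3-phenyloxaziridine (O=S(=O)(N1OC1c1ccccc1)c1ccccc1); chlorotriethylsilane (CC[Si](Cl)(CC)CC)
Why: Kinetic α′-deprotonation gives the cross-conjugated dienolate, which is hydroxylated by the N-sulfonyloxaziridine (Davis oxidation, expected axially and anti to the pseudo-axial H5) and silylated in the same flask; the configuration created at C6 is of no consequence because this carbon is re-enolised in step 6.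

Step 6
Reactants: 10 6-(triethylsilyloxy) enone; 11 formaldehyde; 12 benzoyl chloride
Product: 15 [(1R,5R,6S)-5,6-dihydroxy-2-oxo-1-(triethylsilyloxy)cyclohex-3-en-1-yl]methyl benzoate 5,6-O-butane-2,3-diacetal, via lithium dienolate 13 (not isolated), via lithium aldolate 14 (not isolated)
Conditions: LDA, THF, −78 → −40 °C; CH2O (monomeric, THF), −78 °C; then BzCl, −78 → 0 °C
Reagents that add atoms: formaldehyde 11 (C=O); benzoyl chloride 12 (O=C(Cl)c1ccccc1)
Why: LDA removes the C1–H of 10 (either C1 epimer converges) to give the cross-conjugated lithium dienolate 13, which adds to formaldehyde through a lithium-bridged aldol transition state to give aldolate 14, and benzoyl chloride acylates the primary alkoxide before retro-aldol can set in. The closest known reaction type is the lithium enolate/formaldehyde aldol (α-hydroxymethylation of a ketone) with in situ O-acylation of the aldolate. No ring is closed. The new stereocentre C1 is controlled by the ring: the trans-fused diacetal locks O6 pseudo-equatorial and H6 pseudo-axial, so the electrophile should attack C1 anti to the axial C6–H (staggered, axial attack), which places C7 axial and cis to O6 and moves the silyloxy group into the equatorial position, relieving its eclipsing with O6. The step needs C-attack at C1 without β-elimination of O6 or γ-deprotonation at C5; the in-plane C6–O bond, which cannot overlap with the enolate π system, the small hard electrophile and kinetic amide deprotonation at low temperature should secure this.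

Step 7
Reactants: 15 protected aldol benzoate
Product: 16 [(1R,5R,6S)-1,5,6-trihydroxy-2-oxocyclohex-3-en-1-yl]methyl benzoate
Conditions: TFA/H2O (9:1), 0 °C → rt
Reagents that add atoms: none
Why: Aqueous acid hydrolyses the butane-2,3-diacetal and the triethylsilyl ether, while the benzoate, the enone and the tertiary α-ketol are acid-stable and no stereocentre is touched.

Step 8
Reactants: 16 triol monobenzoate; 17 phenylboronic acid; 12 benzoyl chloride
Product: 20 [(1R,5R,6S)-6-(benzoyloxy)-1,5-dihydroxy-2-oxocyclohex-3-en-1-yl]methyl benzoate (target), via O1/O5-phenylboronate 18 (not isolated), via boronate 6-benzoate 19 (not isolated)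
Conditions: PhB(OH)2, toluene, 4 Å MS, rt; then BzCl, pyridine, DMAP (cat.), 0 °C → rt; then pinacol, rt
Reagents that add atoms: benzoyl chloride 12 (O=C(Cl)c1ccccc1)
Why: Transient boronate protection for regioselective acylation: phenylboronic acid should tie the cis-1,3-diol O1/O5 into a six-membered boronate (the trans-vicinal pairs are poorly bridged), leaving only O6–H for DMAP-catalysed benzoylation, and neutral transesterification with pinacol then frees O1–H and O5–H without acyl migration.

Compound list
1 | (−)-quinic acid, (1S,3R,4S,5R)-1,3,4,5-tetrahydroxycyclohexane-1-carboxylic acid | OC(=O)[C@]1(O)C[C@@H](O)[C@@H](O)[C@H](O)C1 | starting material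
2 | butane-2,3-dione | CC(=O)C(C)=O | starting material
3 | methyl quinate 4,5-O-butane-2,3-diacetal (1-OH, 3-OH free) | COC(=O)[C@]1(O)C[C@@H](O)[C@H]2O[C@](C)(OC)[C@@](C)(OC)O[C@@H]2C1 | intermediate
4 | BDA-protected 1-(hydroxymethyl)cyclohexane-1,3,4,5-tetrol (1-OH, 3-OH, CH2OH free) | OC[C@]1(O)C[C@@H](O)[C@H]2O[C@](C)(OC)[C@@](C)(OC)O[C@@H]2C1 | intermediate
5 | (3R,4R,5R)-3,4,5-trihydroxycyclohexan-1-one 4,5-O-butane-2,3-diacetal | O=C1C[C@@H](O)[C@H]2O[C@](C)(OC)[C@@](C)(OC)O[C@@H]2C1 | intermediate
6 | 3-O-methanesulfonate of 5 | O=C1C[C@@H](OS(C)(=O)=O)[C@H]2O[C@](C)(OC)[C@@](C)(OC)O[C@@H]2C1 | intermediate (not isolated)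
7 | (4R,5R)-4,5-dihydroxycyclohex-2-en-1-one 4,5-O-butane-2,3-diacetal | O=C1C=C[C@H]2O[C@](C)(OC)[C@@](C)(OC)O[C@@H]2C1 | intermediate
8 | sodium cross-conjugated dienolate of 7 (O–Na on C1, C1=C6, C2=C3) | [Na]OC1=C[C@H]2O[C@](C)(OC)[C@@](C)(OC)O[C@@H]2C=C1 | intermediate (not isolated)
9 | sodium alkoxide of the 6-hydroxy derivative of 7 (6-O axial, cis to O5) | O=C1C=C[C@H]2O[C@](C)(OC)[C@@](C)(OC)O[C@@H]2[C@@H]1O[Na] | intermediate (not isolated)
10 | (4R,5S,6S)-6-(triethylsilyloxy)-4,5-dihydroxycyclohex-2-en-1-one 4,5-O-butane-2,3-diacetal | O=C1C=C[C@H]2O[C@](C)(OC)[C@@](C)(OC)O[C@@H]2[C@@H]1O[Si](CC)(CC)CC | intermediate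
11 | formaldehyde (monomeric, generated by cracking paraformaldehyde) | C=O | starting material
12 | benzoyl chloride | O=C(Cl)c1ccccc1 | starting material
13 | lithium dienolate of 10 (O–Li on C2, C1=C2, C3=C4, OSiEt3 on C1) | [Li]OC1=C(O[Si](CC)(CC)CC)[C@H]2O[C@](C)(OC)[C@@](C)(OC)O[C@@H]2C=C1 | intermediate (not isolated)
14 | lithium aldolate: C1 quaternary with CH2OLi (cis to O6) and OSiEt3 (cis to O5), BDA on O5/O6 | [Li]OC[C@]1(O[Si](CC)(CC)CC)C(=O)C=C[C@H]2O[C@](C)(OC)[C@@](C)(OC)O[C@H]12 | intermediate (not isolated)
15 | [(1R,5R,6S)-5,6-dihydroxy-2-oxo-1-(triethylsilyloxy)cyclohex-3-en-1-yl]methyl benzoate 5,6-O-butane-2,3-diacetal | O=C(OC[C@]1(O[Si](CC)(CC)CC)C(=O)C=C[C@H]2O[C@](C)(OC)[C@@](C)(OC)O[C@H]12)c1ccccc1 | intermediate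
16 | [(1R,5R,6S)-1,5,6-trihydroxy-2-oxocyclohex-3-en-1-yl]methyl benzoate | O=C(OC[C@]1(O)C(=O)C=C[C@@H](O)[C@@H]1O)c1ccccc1 | intermediate
17 | phenylboronic acid | OB(O)c1ccccc1 | starting material
18 | cyclic phenylboronate of 16 bridging O1 and O5 (O6–H free) | O=C(OC[C@]1(OB(c2ccccc2)O3)C(=O)C=C[C@@H]3[C@@H]1O)c1ccccc1 | intermediate (not isolated)
19 | 6-O-benzoate of boronate 18 | O=C(OC[C@]1(OB(c2ccccc2)O3)C(=O)C=C[C@@H]3[C@@H]1OC(=O)c1ccccc1)c1ccccc1 | intermediate (not isolated)
20 | [(1R,5R,6S)-6-(benzoyloxy)-1,5-dihydroxy-2-oxocyclohex-3-en-1-yl]methyl benzoate | O=C(OC[C@]1(O)C(=O)C=C[C@@H](O)[C@@H]1OC(=O)c1ccccc1)c1ccccc1 | target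

Total step count: 8. Longest linear sequence: 8 steps (from 1).

Steps most likely to fail

1. Step 6 (key step). Formaldehyde may attack the wrong face of dienolate 13 (equatorial instead of axial attack), removal of the pseudo-equatorial C–H next to the silyloxy group may be slow or misdirected, or retro-aldol may precede acylation. The fallback sets out from 7 and returns at 16; it makes the C7–C1 bond as a C=C bond and delivers the oxygen with a reagent of equatorial preference. Enone 7 is treated with LDA and Eschenmoser's salt to give the Mannich base, the 6-(dimethylaminomethyl) enone F1. Quaternisation with MeI and NaHCO3-induced elimination give the cross-conjugated 6-methylene dienone F2, which is used at once. OsO4 (cat.)/NMO should dihydroxylate the more accessible exocyclic alkene from the equatorial direction (steric approach control of osmylation, in line with Kishi's empirical rule), giving the diol F3 with the tertiary hydroxyl trans to O6. Benzoylation of the primary hydroxyl (BzCl, 2,4,6-collidine, −40 °C) gives the primary benzoate F4, and TFA/H2O removes the diacetal to reach 16.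

2. Step 8. Benzoylation may occur at the less hindered allylic O5, the boronate may form across the wrong pair of hydroxyls, or acyl migration may occur during boronate cleavage. The fallback sets out from 16 and returns at 20. TBSCl/imidazole should silylate the less hindered allylic O5–H to give the 5-O-TBS ether F5; BzCl/DMAP/pyridine then benzoylates the remaining secondary O6–H to give the silylated dibenzoate F6; HF·pyridine (acidic, so no acyl migration) removes the silyl group to give 20.

3. Step 5. The sodium dienolate may undergo β-elimination and aromatisation, may add to the sulfonimine by-product, or the alkoxide may be silylated incompletely. The fallback sets out from 7 and returns at 10. Soft enolisation with TESOTf/Et3N gives the 2-(triethylsilyloxy)diene F7; dimethyldioxirane (acetone/CH2Cl2, −78 → 0 °C, Rubottom oxidation) epoxidises the electron-rich enol ether double bond to the silyloxy epoxide F8, which opens with 1,4-silyl migration to give 10.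

Further compounds
F1 | step 6 | 6-(dimethylaminomethyl) derivative of enone 7 (Mannich base) | O=C1C=C[C@H]2O[C@](C)(OC)[C@@](C)(OC)O[C@@H]2[C@@H]1CN(C)C
F2 | step 6 | 6-methylene derivative of enone 7 (cross-conjugated dienone) | O=C1C=C[C@H]2O[C@](C)(OC)[C@@](C)(OC)O[C@@H]2C1=C
F3 | step 6 | 6-hydroxy-6-(hydroxymethyl) derivative of enone 7 (tertiary OH trans to O5 of the enone, target configuration) | OC[C@]1(O)C(=O)C=C[C@H]2O[C@](C)(OC)[C@@](C)(OC)O[C@H]12
F4 | step 6 | primary benzoate of F3 (5,6-O-butane-2,3-diacetal of 16) | O=C(OC[C@]1(O)C(=O)C=C[C@H]2O[C@](C)(OC)[C@@](C)(OC)O[C@H]12)c1ccccc1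
F5 | step 8 | 5-O-tert-butyldimethylsilyl ether of 16 | O=C(OC[C@]1(O)C(=O)C=C[C@@H](O[Si](C)(C)C(C)(C)C)[C@@H]1O)c1ccccc1
F6 | step 8 | 5-O-tert-butyldimethylsilyl ether of 20 | O=C(OC[C@]1(O)C(=O)C=C[C@@H](O[Si](C)(C)C(C)(C)C)[C@@H]1OC(=O)c1ccccc1)c1ccccc1
F7 | step 5 | triethylsilyl dienol ether of 7 (2-silyloxy-1,3-diene) | CC[Si](CC)(CC)OC1=C[C@H]2O[C@](C)(OC)[C@@](C)(OC)O[C@@H]2C=C1
F8 | step 5 | silyloxy epoxide of F7 (epoxide on the face anti to the pseudo-axial H5) | CC[Si](CC)(CC)O[C@]12O[C@H]1[C@H]3O[C@](C)(OC)[C@@](C)(OC)O[C@@H]3C=C2
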